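## Retrosynthetic overview

1. The target (drawn as the open 12‑aldehyde/11‑acid) comes from mild acid hydrolysis of a 12‑methoxy‑11,12‑olide (pseudoester) that masks aldehyde and acid together; the C6 trienoate comes from Steglich acylation of a 6α‑OH.
2. The 6α,9α‑diol comes from α‑face singlet‑oxygen [4+2] addition to a ring B 6,8‑diene followed by O–O reduction, which sets C6 and C9 together.
3. The diene pseudoester comes from C12 formylation of a dienyl triflate, itself from α′,β′‑dehydrogenation of a bicyclic β‑keto ester.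
4. The bicyclic β‑keto ester comes from an organocatalytic (chiral IDPi Brønsted acid) enantioselective polyene cyclization of an achiral geranylated acetoacetate. Ring A, then ring B, close in one cascade and C5 and C10 are set; the lactone ring is closed in step 6 and opened in step 9.
5. The acyclic precursor comes from methyl acetoacetate dianion and geranyl bromide.

## Assumptions

- Drimane numbering is used for positions: C1–C10 are the decalin carbons, C11 is on C9, C12 is on C8; α is the face opposite the C10 methyl.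
- The open aldehyde‑acid of the target and its 12‑hydroxy‑11,12‑olide lactol are ring–chain tautomers of one compound; the hydrolysis product of step 9 is taken as the target as drawn.
- (2E,4E,6E)‑Octa‑2,4,6‑trienoic acid is taken as commercially available.
- In step 2 the (S,S) catalyst is assumed to give the (5S,10S) series; its antipode is used if the sense of induction proves opposite.

## Route

Step 1
Reactants: 1 methyl acetoacetate; 2 geranyl bromide
Product: 4 methyl (6E)-7,11-dimethyl-3-oxododeca-6,10-dienoate, via dilithium dianion 3 (not isolated)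
Conditions: LiN(iPr)2 (2.1 equiv), THF, 0 °C; then 2, 0 °C → rt; 1 M HCl
Reagents that add atoms: none
Why: Weiler dianion alkylation: the terminal carbon of the acetoacetate dianion is the most nucleophilic site and displaces the allylic bromide by SN2 without touching the E olefin; no stereocenter is formed.

Step 2
Reactants: 4 methyl (6E)-7,11-dimethyl-3-oxododeca-6,10-dienoate
Product: 5 methyl (1R,4aS,8aS)-5,5,8a-trimethyl-2-oxodecahydronaphthalene-1-carboxylate (trans-decalin; 5α-H, 9β-CO2Me, 10β-Me)
Conditions: (S,S)-IDPi (confined BINOL-derived imidodiphosphorimidate Brønsted acid with 3,3′-aryl pockets and perfluoroalkylsulfonyl imide core, 5 mol %), (CF3)3COH, −10 °C, 48 h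
Reagents that add atoms: none
Why: Proposed new method: the confined chiral acid protonates the terminal isopropylidene olefin of 4 held in a chair–chair fold inside its pocket, the 6,7-olefin adds anti (Stork–Eschenmoser) and the enol carbon of the β-keto ester closes ring B, so the catalyst's face selection in the first C–C bond formation sets C5 (S), the concerted anti addition relays it to C10 (S, trans ring fusion) and C9 equilibrates to the equatorial ester; the closest known reaction type is the IDPi-catalysed asymmetric polyene cyclization of homofarnesol-type substrates terminated by an oxygen nucleophile (and the racemic SnCl4 cyclization of this same keto ester), extended here to an enol carbon terminator.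

Step 3
Reactants: 5 methyl (1R,4aS,8aS)-5,5,8a-trimethyl-2-oxodecahydronaphthalene-1-carboxylate
Product: 9 methyl (1R,4aS,8aS)-5,5,8a-trimethyl-2-oxo-1,2,4a,5,6,7,8,8a-octahydronaphthalene-1-carboxylate (6-en-8-one; in equilibrium with its dienol), via dilithium dianion 6 (not isolated), via phenylselenide 7 (not isolated), via selenoxide 8 (not isolated)
Conditions: LiN(iPr)2 (2.2 equiv), THF, −78 → 0 °C; PhSeBr (1.0 equiv), −78 °C; 1 M HCl; then 30% H2O2, pyridine, CH2Cl2, 0 °C → rt
Reagents that add atoms: none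
Why: Kinetic dianion formation exposes the α′ carbon (C7), which is selenenylated selectively, and selenoxide syn-elimination (Reich) can only run toward C6, giving the enone; C5 and C10 are untouched and C9 is planarised in the next step.

Step 4
Reactants: 9 methyl (1R,4aS,8aS)-5,5,8a-trimethyl-2-oxo-1,2,4a,5,6,7,8,8a-octahydronaphthalene-1-carboxylate
Product: 10 methyl (4aS,8aS)-5,5,8a-trimethyl-2-(trifluoromethanesulfonyloxy)-4a,5,6,7,8,8a-hexahydronaphthalene-1-carboxylate (6,8-dienyl triflate)
Conditions: Tf2O, iPr2NEt, CH2Cl2, −78 → 0 °C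
Reagents that add atoms: triflic anhydride, O=S(=O)(OS(=O)(=O)C(F)(F)F)C(F)(F)F
Why: Enol triflate formation: O-sulfonylation of the enolised β-keto ester (C9–H is the only strongly acidic proton) fixes the C8=C9 double bond and gives a coupling-ready dienyl triflate; no stereocenter is affected.

Step 5
Reactants: 10 methyl (4aS,8aS)-5,5,8a-trimethyl-2-(trifluoromethanesulfonyloxy)-4a,5,6,7,8,8a-hexahydronaphthalene-1-carboxylate
Product: 11 methyl (4aS,8aS)-2-formyl-5,5,8a-trimethyl-4a,5,6,7,8,8a-hexahydronaphthalene-1-carboxylate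
Conditions: Pd(PPh3)4 (5 mol %), CO (1 atm), Bu3SnH (1.1 equiv, slow addition), THF, 50 °C
Reagents that add atoms: carbon monoxide, [C-]#[O+]
Why: Stille reductive carbonylation (formylation): oxidative addition of the vinyl triflate to zerovalent palladium, CO insertion and hydride transfer from tin install the C12 aldehyde with the diene intact.

Step 6
Reactants: 11 methyl (4aS,8aS)-2-formyl-5,5,8a-trimethyl-4a,5,6,7,8,8a-hexahydronaphthalene-1-carboxylate
Product: 12 (5aS,9aS)-3-methoxy-6,6,9a-trimethyl-5a,6,7,8,9,9a-hexahydronaphtho[1,2-c]furan-1(3H)-one (12-methoxydrima-6,8-dien-11,12-olide, both C12 epimers)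
Conditions: MeOH (10 equiv), CSA (10 mol %), PhMe, 80 °C
Reagents that add atoms: methanol, CO
Why: Acid-catalysed pseudoester formation, the known behaviour of cis-β-formylacrylates: methanol adds to the aldehyde and the hemiacetal OH lactonises onto the cis-disposed C11 ester with loss of MeOH, masking aldehyde and acid as one 5-methoxybutenolide; the C12 epimers converge in step 9.

Step 7
Reactants: 12 (5aS,9aS)-3-methoxy-6,6,9a-trimethyl-5a,6,7,8,9,9a-hexahydronaphtho[1,2-c]furan-1(3H)-one
Product: 14 (5S,5aS,9aS,9bS)-5,9b-dihydroxy-3-methoxy-6,6,9a-trimethyl-5,5a,6,7,8,9,9a,9b-octahydronaphtho[1,2-c]furan-1(3H)-one (6α,9α-dihydroxy-12-methoxydrim-7-en-11,12-olide), via endoperoxide 13 (not isolated)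
Conditions: O2, TPP (1 mol %), hν (white LED), CH2Cl2, 0 °C; then Zn, AcOH, 0 °C → rt
Reagents that add atoms: dioxygen, O=O
Why: Singlet-oxygen [4+2] cycloaddition to the s-cis ring B diene takes place on the α face, opposite the axial 10β- and 4β-methyl groups (as in ergosterol peroxide formation), so both C6–O and C9–O are formed α (6S, 9S), and Zn/AcOH reduction of the O–O bond gives the cis-1,4-diol with the 7,8-olefin.

Step 8
Reactants: 14 6α,9α-dihydroxy-12-methoxydrim-7-en-11,12-olide; 15 (2E,4E,6E)-octa-2,4,6-trienoic acid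
Product: 16 (5S,5aS,9aS,9bS)-9b-hydroxy-3-methoxy-6,6,9a-trimethyl-1-oxo-1,3,5,5a,6,7,8,9,9a,9b-decahydronaphtho[1,2-c]furan-5-yl (2E,4E,6E)-octa-2,4,6-trienoate
Conditions: 15 (1.5 equiv), DIC, DMAP, CH2Cl2, 0 °C → rt
Reagents that add atoms: none
Why: Steglich esterification acylates the secondary allylic 6α-OH selectively because the 9α-OH is tertiary, neopentyl and α to the lactone carbonyl; acyl transfer to oxygen retains the C6 configuration.

Step 9
Reactants: 16 12-methoxy-6α-[(2E,4E,6E)-octa-2,4,6-trienoyloxy]-9α-hydroxydrim-7-en-11,12-olide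
Product: 17 (1S,4S,4aS,8aS)-2-formyl-1-hydroxy-5,5,8a-trimethyl-4-[(2E,4E,6E)-octa-2,4,6-trienoyloxy]-1,4,4a,5,6,7,8,8a-octahydronaphthalene-1-carboxylic acid (target)
Conditions: 1 M HCl, THF, 40 °C
Reagents that add atoms: water, O
Why: Acid-catalysed acetal (pseudoester) hydrolysis through an allylic oxocarbenium ion releases methanol and unmasks the 12-aldehyde and 11-carboxylic acid, while the hindered trienoate and the tertiary α-hydroxy acid centre are stable to dilute acid; no stereocenter is touched.

## Compound list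

1 | methyl acetoacetate | COC(=O)CC(C)=O | starting material
2 | geranyl bromide, (2E)-1-bromo-3,7-dimethylocta-2,6-diene | CC(C)=CCC/C(C)=C/CBr | starting material
3 | dilithium dianion of methyl acetoacetate | [Li+].[Li+].COC([O-])=CC([O-])=C | intermediate
4 | methyl (6E)-7,11-dimethyl-3-oxododeca-6,10-dienoate | COC(=O)CC(=O)CC/C=C(\C)CCC=C(C)C | intermediate
5 | methyl (1R,4aS,8aS)-5,5,8a-trimethyl-2-oxodecahydronaphthalene-1-carboxylate | C1CC(=O)[C@H](C(=O)OC)[C@@]2(C)CCCC(C)(C)[C@H]12 | intermediate
6 | dilithium dianion of 5 (C7/C9 bis-enolate) | [Li+].[Li+].C1C=C([O-])C(=C([O-])OC)[C@@]2(C)CCCC(C)(C)[C@H]12 | intermediate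
7 | methyl (1R,4aS,8aS)-5,5,8a-trimethyl-2-oxo-3-(phenylselanyl)decahydronaphthalene-1-carboxylate (C7 epimers) | C1C([Se]c3ccccc3)C(=O)[C@H](C(=O)OC)[C@@]2(C)CCCC(C)(C)[C@H]12 | intermediate
8 | selenoxide of 7, 3-(phenylseleninyl) compound | C1C([Se](=O)c3ccccc3)C(=O)[C@H](C(=O)OC)[C@@]2(C)CCCC(C)(C)[C@H]12 | intermediate
9 | methyl (1R,4aS,8aS)-5,5,8a-trimethyl-2-oxo-1,2,4a,5,6,7,8,8a-octahydronaphthalene-1-carboxylate | C1=CC(=O)[C@H](C(=O)OC)[C@@]2(C)CCCC(C)(C)[C@H]12 | intermediate
10 | methyl (4aS,8aS)-5,5,8a-trimethyl-2-(trifluoromethanesulfonyloxy)-4a,5,6,7,8,8a-hexahydronaphthalene-1-carboxylate | C1=CC(OS(=O)(=O)C(F)(F)F)=C(C(=O)OC)[C@@]2(C)CCCC(C)(C)[C@H]12 | intermediate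
11 | methyl (4aS,8aS)-2-formyl-5,5,8a-trimethyl-4a,5,6,7,8,8a-hexahydronaphthalene-1-carboxylate | C1=CC(C=O)=C(C(=O)OC)[C@@]2(C)CCCC(C)(C)[C@H]12 | intermediate
12 | (5aS,9aS)-3-methoxy-6,6,9a-trimethyl-5a,6,7,8,9,9a-hexahydronaphtho[1,2-c]furan-1(3H)-one (C12 epimer mixture) | C1=CC3=C(C(=O)OC3OC)[C@@]2(C)CCCC(C)(C)[C@H]12 | intermediate
13 | 6α,9α-epidioxy-12-methoxydrim-7-en-11,12-olide | O5[C@H]1C=C3[C@](O5)(C(=O)OC3OC)[C@@]2(C)CCCC(C)(C)[C@H]12 | intermediate
14 | (5S,5aS,9aS,9bS)-5,9b-dihydroxy-3-methoxy-6,6,9a-trimethyl-5,5a,6,7,8,9,9a,9b-octahydronaphtho[1,2-c]furan-1(3H)-one | O[C@H]1C=C3[C@](O)(C(=O)OC3OC)[C@@]2(C)CCCC(C)(C)[C@H]12 | intermediate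
15 | (2E,4E,6E)-octa-2,4,6-trienoic acid | C/C=C/C=C/C=C/C(=O)O | starting material
16 | 12-methoxy-9α-hydroxy-6α-[(2E,4E,6E)-octa-2,4,6-trienoyloxy]drim-7-en-11,12-olide | C/C=C/C=C/C=C/C(=O)O[C@H]1C=C3[C@](O)(C(=O)OC3OC)[C@@]2(C)CCCC(C)(C)[C@H]12 | intermediate
17 | (1S,4S,4aS,8aS)-2-formyl-1-hydroxy-5,5,8a-trimethyl-4-[(2E,4E,6E)-octa-2,4,6-trienoyloxy]-1,4,4a,5,6,7,8,8a-octahydronaphthalene-1-carboxylic acid | C/C=C/C=C/C=C/C(=O)O[C@H]1C=C(C=O)[C@](O)(C(=O)O)[C@@]2(C)CCCC(C)(C)[C@H]12 | target

## Step count and risks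

Total steps: 9. Longest linear sequence: 9 (1/2 → 17; acid 15 is bought).

**Step 2 (new cyclization).** Risks are termination through the enol oxygen instead of carbon, arrest after ring A, and low ee with a carbonyl-bearing substrate. Fallback, from 4 back to 5: move the asymmetric induction to an organocatalytic Shi epoxidation. Compound 4 is epoxidised at the terminal olefin with the ent-Shi ketone (L-fructose-derived) and KHSO5 (Oxone) at pH 10.5. The reaction is stopped at partial conversion because the internal olefin is only modestly less reactive, and 4 is recycled. This gives methyl (6E,10S)-10,11-epoxy-7,11-dimethyl-3-oxododec-6-enoate F1. SnCl4 in CH2Cl2 at −78 °C then triggers the well-precedented epoxide-initiated cyclization terminated by the β-keto ester, in which the epoxide stereocenter controls C5 and C10, giving methyl 3β-hydroxy-8-oxo-12-nordriman-11-oate F2. Thiocarbonyldiimidazole converts F2 into its 3-O-(imidazol-1-ylthiocarbonyl) derivative F3, and Barton–McCombie reduction (Bu3SnH, AIBN, PhMe, 110 °C) removes the C3 oxygen to give 5, where the route resumes.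

**Step 6 (direct ester-to-pseudoester exchange).** The C11 ester is flanked by a quaternary carbon and the open dimethyl acetal ester may persist. Fallback, from 11 back to 12: saponify first, using the neighbouring formyl group (attack of the aldehyde hydrate anion on the ester; LiOH, THF/H2O, 0 °C, then acid) to give the pseudoacid 12-hydroxydrima-6,8-dien-11,12-olide F4. Fischer-type pseudo-esterification of F4 (MeOH, CSA, rt) then gives 12.

**Step 7 (photooxygenation of a lactone-conjugated diene).** The diene is electron-poor, so the [4+2] may be slow and ene products may compete. Fallback, from 10 back to 14: carry C12 as a methyl group through the oxygenation and oxidise it afterwards. Compound 10 is cross-coupled with MeMgBr and catalytic Fe(acac)3 (THF/NMP, −30 °C) to give the more electron-rich methyl drima-6,8-dien-11-oate F5. Photooxygenation as in step 7 gives methyl 6α,9α-epidioxydrim-7-en-11-oate F6, and Zn/AcOH reduces it to methyl 6α,9α-dihydroxydrim-7-en-11-oate F7. SeO2 with t-BuOOH (CH2Cl2, rt) oxidises the only allylic C–H site at the more substituted olefin terminus, the C12 methyl, to give methyl 6α,9α-dihydroxy-12-oxodrim-7-en-11-oate F8. CSA in MeOH/PhMe closes the pseudoester to give 14.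

## Further compounds

F1 | step 2 | methyl (6E,10S)-10,11-epoxy-7,11-dimethyl-3-oxododec-6-enoate | COC(=O)CC(=O)CC/C=C(\C)CC[C@@H]1OC1(C)C
F2 | step 2 | methyl (1R,4aR,6S,8aS)-6-hydroxy-5,5,8a-trimethyl-2-oxodecahydronaphthalene-1-carboxylate (methyl 3β-hydroxy-8-oxo-12-nordriman-11-oate) | C1CC(=O)[C@H](C(=O)OC)[C@@]2(C)CC[C@H](O)C(C)(C)[C@H]12
F3 | step 2 | 3-O-(imidazol-1-ylthiocarbonyl) derivative of F2 | C1CC(=O)[C@H](C(=O)OC)[C@@]2(C)CC[C@H](OC(=S)n3ccnc3)C(C)(C)[C@H]12
F4 | step 6 | (5aS,9aS)-3-hydroxy-6,6,9a-trimethyl-5a,6,7,8,9,9a-hexahydronaphtho[1,2-c]furan-1(3H)-one (12-hydroxydrima-6,8-dien-11,12-olide) | C1=CC3=C(C(=O)OC3O)[C@@]2(C)CCCC(C)(C)[C@H]12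
F5 | step 7 | methyl (4aS,8aS)-2,5,5,8a-tetramethyl-4a,5,6,7,8,8a-hexahydronaphthalene-1-carboxylate (methyl drima-6,8-dien-11-oate) | C1=CC(C)=C(C(=O)OC)[C@@]2(C)CCCC(C)(C)[C@H]12
F6 | step 7 | methyl 6α,9α-epidioxydrim-7-en-11-oate | O5[C@H]1C=C(C)[C@](O5)(C(=O)OC)[C@@]2(C)CCCC(C)(C)[C@H]12
F7 | step 7 | methyl (1R,4S,4aS,8aS)-1,4-dihydroxy-2,5,5,8a-tetramethyl-1,4,4a,5,6,7,8,8a-octahydronaphthalene-1-carboxylate (methyl 6α,9α-dihydroxydrim-7-en-11-oate) | O[C@H]1C=C(C)[C@](O)(C(=O)OC)[C@@]2(C)CCCC(C)(C)[C@H]12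
F8 | step 7 | methyl 6α,9α-dihydroxy-12-oxodrim-7-en-11-oate | O[C@H]1C=C(C=O)[C@](O)(C(=O)OC)[C@@]2(C)CCCC(C)(C)[C@H]12
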